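Atoms carry the numbering of the target throughout: C1–C10 ring carbons, C11–C13 lactone carbons (C12 carbonyl, C13 exocyclic), C14 the methyl on C10, C15 the methyl on C4.

## Analysis of the target

Eupaheliangolide A, compound 33, is a heliangolide: a ten-membered carbocycle C1–C10 carrying a cross-conjugated dienone, with the E alkene C1=C2 and the Z alkene C4=C5 (C15 on C4) on either side of the C3 ketone, fused at C6/C7 to an α-methylene-γ-butyrolactone (O6–C12(=O)–C11(=C13)). The four stereocentres are all R: C6 and C7 make up the trans lactone fusion, C8 carries the tiglate with O8 anti to O6 along the chain C5–C9, and C10 is a tertiary carbinol (C14) that is 1,3-anti to O8. Sensitive groups are three Michael acceptor sites (C13, C1, C5), a tertiary allylic alcohol, an ester that can be lost by elimination across C7–C8, and a lactone that can migrate from O6 to O8 once O8 is free. The difficulty lies in the strained ten-membered ring with one E and one Z enone, and in the remote C10 centre, which nothing controls in an open chain. The strategy rests on one feature: C10 is 1,3 to O8 and bonded to C1, the β-carbon of the C1=C2–C3(=O) enone. Held in a 1,3-dioxane with O8, C10 can be generated as an α-oxy radical and C1 can accept it, so the C1–C10 bond, the ring and the C10 configuration arise in one event.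

## Retrosynthetic reasoning

**Endgame, 33 back to 27.** The exocyclic methylene is the most reactive acceptor and is restored last, by elimination of the C13 mesylate 32 made from alcohol 31. The tiglate comes from tiglic acid 29 and the C8 hydroxyl of diol 28, where the tertiary C10 hydroxyl needs no protection. Diol 28 is the hydrolysis product of the 8,10-acetonide 27. The C13 oxygen is carried as a TBDPS ether so that it survives that hydrolysis.

**C1–C10, 27 back to 25.** This bond is cut because it is the only ring bond whose formation can also set C10. In seco acid 25 the carboxyl group sits on C10 and C1 carries a phenylsulfonyl group. Decarboxylation gives one dioxanyl radical from either C10 epimer, so C10 need not be controlled beforehand. The forward step must close the ring 10-endo, bring C1 in axially and regenerate the C1=C2 alkene by loss of the sulfonyl group. C11=C13 must be saturated at this stage so that the radical has only one strong acceptor.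

**C3–C4, 25 back to 21 and 24.** The sulfonyl enone is too electrophilic to carry through several steps, so it is attached last by carbonylative Stille coupling of vinyl iodide 21 with stannane 24. Stannane 24 comes from bis-stannane 22 and sulfonyl chloride 23. The robust Z-iodoalkene thus serves as the C4 handle throughout.

**Acid and acetonide, 21 back to 18.** A carboxyl group on C10 at the ester or acid level would lactonise onto O8 as soon as O8 is free, so the carboxyl carbon is carried as a silyl-protected primary alcohol. It is released as alcohol 20 and oxidised only after O8 and O10 are locked in acetonide 19, which is made from diol 18.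

**C8 configuration and methylene mask, 18 back to 13.** The Barbier adduct 13 is expected to be the 7,8-anti (8S) alcohol, whereas the target needs 8R. C8 is therefore inverted by a Mitsunobu reaction of alcohol 16 to ester 17, and the ester is removed to give diol 18. Before that, the methylene lactone of 13 is masked by conjugate borylation to boronate 14, oxidation to alcohol 15 and silylation to 16, because the nucleophiles of the inversion and ester cleavage steps would add to it.

**C7–C8, 13 back to 8 and 12.** Allylation of aldehyde 12 by bromomethylbutenolide 8 is the most convergent cut. It joins the two halves, sets C7 trans to the C6 substituent and creates the lactone in its final position. Aldehyde 12 may be racemic because its carbinol carbon becomes C10.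

**Butenolide, 8 back to 5 and 6.** The ring is closed at C7=C11 by metathesis of ester 7, made from alcohol 5 and acid 6. This supplies C11–C13 with the bromide already in place.

**C6 and the Z-iodoalkene, 5 back to 1 and 2.** Alcohol 5 is the slow-reacting enantiomer in a lipase resolution of racemate 4. Racemate 4 arises by trans-hydroalumination and iodination of enynol 3, itself from acrolein 1 and Grignard reagent 2.

**Aldehyde, 12 back to 9 and 10.** Aldehyde 12 arises by ozonolysis of homoallylic alcohol 11, which is made from ketone 9 and Grignard reagent 10.

## Alternatives that were turned down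

Alternative 1: The ring would be opened at C6–C7. An open-chain substrate with an aldehyde at C6 and a 2-(bromomethyl)acrylate terminus would be treated with CrCl2; the allylchromium formed at C13 would attack the aldehyde through C7 and deliver the carbocyclic anti hydroxy ester A1, whose C6 hydroxyl later closes the lactone.
- For: allylchromium species equilibrate, so either bromide geometry gives the anti (trans-lactone) relation in A1 through a chair; the acrylate is already present, so no methylene masking is needed; medium-ring closures of this kind are well precedented.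
- Against: the open-chain substrate must already hold C8 and the C10 tertiary carbinol in defined absolute configuration, plus a protected C3 carbinol that is later destroyed. The Z-enal at C4–C6 can isomerise under Lewis-acidic trivalent chromium. Facial selectivity relative to C8 depends on macrocyclic conformation. After A1 is formed, C3 must be unmasked and oxidised and O8 selectively desilylated and acylated.
- Comparison: the route through A1 is stronger in precedent and in leaving the methylene lactone unmasked. The chosen route offers instead that C10 is never controlled in an open chain and that the dienone is formed at its final oxidation level in the ring-closing step.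

Alternative 2: The ten-membered ring would come from a cis-fused decalin whose two ring-fusion carbons, the later C3 and C8, both carry hydroxyl groups. Glycol cleavage with Pb(OAc)4 would break the C3–C8 bond, open rings A and B together and leave the ten-membered 3,8-diketone A2.
- For: the ring arises by fragmentation of a strain-free bicycle with no entropic penalty or high dilution; the six-membered ring guarantees the Z geometry of C4=C5; decalin stereocontrol is classical.
- Against: A2 lacks C1=C2 and has a ketone at C8. It is a β-hydroxy ketone (C10–OH/C8=O) open to retro-aldol ring opening, C7–H becomes acidic, and a 3,8-diketone in a ten-membered ring invites transannular aldol reaction. A late dehydrogenation and a stereoselective C8 reduction beside the enone are still required. The decalin with a fully substituted fusion diol, lactone and C10 carbinol would be long to make.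
- Comparison: the route through A2 is stronger in the reliability of ring formation. The chosen route is shorter and delivers the ring with C8 already set and no redox corrections on a fragile diketone.

Alternative 3: The ring would be cut at C7–C8, the same bond that joins the two fragments in the chosen route, but it would be made last and inside the macrocycle. Indium metal would insert into the C13–Br bond of a bromomethylbutenolide tethered to a C8 aldehyde, and the allylindium would add through C7 with shift of the alkene to C11=C13. The product of this closure is compound A3, which is the target without its tigloyl group.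
- For: it is the most convergent plan. Ring, C7, C8 and the methylene lactone form at once, and A3 is one acylation from the target.
- Against: the ring-locked allylmetal has C6 trans to the metal-bearing carbon, so a closed chair transition state should place the C8 hydroxyl on the wrong side and give the 8-epimer of A3; in a macrocyclic closure this cannot be corrected before the ring exists. The substrate would hold the full dienone next to a β-hydroxy aldehyde (retro-aldol, dehydration), and indium metal can reduce or allylate the dienone. C10 must be made enantiopure in an open chain.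
- Comparison: if the closure gave A3 with the right configuration at C8, this plan would be some eight steps shorter, which the chosen route cannot match. The chosen route uses the same disconnection between two fragments, where C8 can be inverted on a simple intermediate, and confines the risk to one step with a clear stereochemical model.

Key step: step 18

Remark: C10 is carried as both epimers from step 8 and C11 as both epimers from step 9, since step 18 erases and resets C10 and step 22 erases C11; the SMILES leave these centres open.
Assumption: the zinc Barbier reaction of step 8 follows the closed chair transition state and gives the 7,8-anti (8S) alcohol, which is why C8 is inverted in step 11.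

## Route

Step 1
Reactants: 1 acrolein; 2 1-propynylmagnesium bromide
Product: 3 rac-hex-1-en-4-yn-3-ol
Conditions: THF, −78 to 0 °C; aq. NH4Cl
Reagents that add atoms: none
Why: 1,2-Addition of an alkynyl Grignard reagent to an enal at low temperature; it joins C5–C6 and brings in C4, C15 and the vinyl group that becomes C7.

Step 2
Reactants: 3 rac-hex-1-en-4-yn-3-ol
Product: 4 rac-(4Z)-5-iodohexa-1,4-dien-3-ol
Conditions: NaAlH2(OCH2CH2OMe)2, THF, 0 °C to rt; EtOAc; then I2, −78 °C
Reagents that add atoms: iodine, II
Why: Alkoxide-directed trans-hydroalumination of the propargylic alcohol puts hydride on C5 and aluminium on C4; iodinolysis with retention should give the iodide cis to C6, which is the Z geometry of C4=C5 in the target.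

Step 3
Reactants: 4 rac-(4Z)-5-iodohexa-1,4-dien-3-ol
Product: 5 (3S,4Z)-5-iodohexa-1,4-dien-3-ol
Conditions: Novozym 435 (immobilised Candida antarctica lipase B), vinyl acetate, MTBE, 30 °C, to about 55% conversion; chromatography
Reagents that add atoms: none
Why: Lipase-catalysed kinetic resolution by acetylation; with vinyl as the medium and iodopropenyl as the large group the (R)-alcohol should be acetylated (Kazlauskas rule) and the (S)-alcohol recovered, which has the C6 arrangement of the target.

Step 4
Reactants: 5 (3S,4Z)-5-iodohexa-1,4-dien-3-ol; 6 2-(bromomethyl)prop-2-enoic acid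
Product: 7 (3S,4Z)-5-iodohexa-1,4-dien-3-yl 2-(bromomethyl)prop-2-enoate
Conditions: DCC, DMAP (5 mol %), CH2Cl2, −20 to 0 °C
Reagents that add atoms: none
Why: Steglich esterification of a secondary allylic alcohol; low temperature and little DMAP keep the allylic bromide intact.

Step 5
Reactants: 7 (3S,4Z)-5-iodohexa-1,4-dien-3-yl 2-(bromomethyl)prop-2-enoate
Product: 8 (5S)-3-(bromomethyl)-5-[(1Z)-2-iodoprop-1-en-1-yl]furan-2(5H)-one
Conditions: second-generation Grubbs catalyst (5 mol %), CH2Cl2 (5 mM), 40 °C
Reagents that add atoms: none
Why: Ring-closing metathesis between the vinyl group and the 2-substituted acrylate forms the butenolide (C7=C11); the trisubstituted iodoalkene is too hindered to take part.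

Step 6
Reactants: 9 1-[(tert-butyldimethylsilyl)oxy]propan-2-one; 10 allylmagnesium bromide
Product: 11 rac-1-[(tert-butyldimethylsilyl)oxy]-2-methylpent-4-en-2-ol
Conditions: THF, −78 °C; aq. NH4Cl
Reagents that add atoms: none
Why: Grignard addition to a ketone gives the tertiary carbinol that becomes C10, with C14 and the masked carboxyl carbon attached.

Step 7
Reactants: 11 rac-1-[(tert-butyldimethylsilyl)oxy]-2-methylpent-4-en-2-ol
Product: 12 rac-4-[(tert-butyldimethylsilyl)oxy]-3-hydroxy-3-methylbutanal
Conditions: O3, CH2Cl2, −78 °C; then PPh3
Reagents that add atoms: ozone, [O-][O+]=O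
Why: Ozonolysis with reductive work-up cleaves the terminal alkene to the C8 aldehyde; the β-hydroxy aldehyde is used crude.

Step 8
Reactants: 8 (5S)-3-(bromomethyl)-5-[(1Z)-2-iodoprop-1-en-1-yl]furan-2(5H)-one; 12 rac-4-[(tert-butyldimethylsilyl)oxy]-3-hydroxy-3-methylbutanal
Product: 13 anti Barbier adduct: 6,7-trans α-methylene-γ-lactone with the (Z)-2-iodopropenyl group on C6 and the (8S)-CH(OH)–CH2–C(CH3)(OH)–CH2OTBS chain on C7 (C10 epimers)
Conditions: Zn dust, THF/sat. aq. NH4Cl (3:1), 0 °C to rt
Reagents that add atoms: none
Why: Zinc Barbier allylation of an aldehyde with a 3-(bromomethyl)butenolide: the allylzinc reacts at C7 on the face anti to the C6 substituent, which sets C7 (6,7-trans); the ring holds C6 trans to the CH2Zn carbon, so a chair transition state with the aldehyde chain equatorial should give the 7,8-anti (8S) alcohol. The remote carbinol centre of 12 has little influence and both C10 epimers are carried on.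

Step 9
Reactants: 13 anti Barbier adduct
Product: 15 (8S) 13-hydroxy lactone (C11 saturated, CH2OH on C11; C10 and C11 epimers), via C13 pinacol boronate 14 (not isolated)
Conditions: B2pin2, CuCl (5 mol %), Xantphos (5 mol %), NaOtBu (10 mol %), MeOH (2 equiv), THF, rt; then NaBO3·4H2O, THF/H2O, rt
Reagents that add atoms: sodium perborate, [Na+].[O-]OB=O
Why: Copper-catalysed conjugate borylation of the unhindered methylene lactone puts boron on C13 and a proton on C11; perborate oxidises the C–B bond to the primary alcohol. The vinyl iodide is spared because its borylation would need stoichiometric alkoxide.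

Step 10
Reactants: 15 (8S) 13-hydroxy lactone
Product: 16 (8S) 13-O-TBDPS ether
Conditions: TBDPSCl, imidazole, DMF, 0 °C
Reagents that add atoms: tert-butyl(chloro)diphenylsilane, CC(C)(C)[Si](Cl)(c1ccccc1)c1ccccc1
Why: Silylation of the primary hydroxyl in preference to the hindered secondary and the tertiary one; TBDPS is chosen to survive the acid of step 19.

Step 11
Reactants: 16 (8S) 13-O-TBDPS ether
Product: 17 (8R) 8-O-(4-nitrobenzoate)
Conditions: 4-nitrobenzoic acid, PPh3, DIAD, toluene, 0 °C to rt
Reagents that add atoms: 4-nitrobenzoic acid, O=C(O)c1ccc(cc1)[N+](=O)[O-]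
Why: Mitsunobu esterification displaces the activated C8 oxygen by carboxylate with inversion (SN2), giving the 8R configuration of the target; the tertiary C10 hydroxyl does not react.

Step 12
Reactants: 17 (8R) 8-O-(4-nitrobenzoate)
Product: 18 (8R) 8,10-diol
Conditions: K2CO3, MeOH, 0 °C
Reagents that add atoms: none
Why: Methanolysis of the activated aryl ester is much faster than attack on the hindered lactone; in the 8R series a lactone on O8 would be cis-substituted, so the O6 lactone should stay where it is.

Step 13
Reactants: 18 (8R) 8,10-diol
Product: 19 8,10-acetonide (C7 on the dioxane C8 position; CH3 and CH2OTBS on C10; C10 and C11 epimers)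
Conditions: 2-methoxypropene, PPTS (10 mol %), CH2Cl2, 0 °C
Reagents that add atoms: 2-methoxypropene, C=C(C)OC
Why: Kinetic ketalisation of the secondary/tertiary 1,3-diol to the 1,3-dioxane, the only diol available.

Step 14
Reactants: 19 8,10-acetonide
Product: 20 primary alcohol (CH2OH on C10)
Conditions: HF·pyridine, pyridine, THF, 0 °C
Reagents that add atoms: none
Why: Buffered HF·pyridine removes the TBS ether while the far more robust TBDPS ether and the acetonide remain.

Step 15
Reactants: 20 primary alcohol
Product: 21 carboxylic acid (CO2H on C10; C10 and C11 epimers)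
Conditions: TEMPO (10 mol %), NaClO2, NaOCl (5 mol %), MeCN/phosphate buffer pH 6.7, 35 °C
Reagents that add atoms: sodium chlorite, [Na+].[O-]Cl=O
Why: TEMPO/chlorite oxidation of a primary alcohol to the acid at near-neutral pH, which the acetonide, lactone and vinyl iodide tolerate; the α-carbon is quaternary, so nothing can epimerise.

Step 16
Reactants: 22 (E)-1,2-bis(tributylstannyl)ethene; 23 benzenesulfonyl chloride
Product: 24 (E)-tributyl[2-(phenylsulfonyl)ethenyl]stannane
Conditions: Pd(PPh3)4 (2 mol %), THF, 65 °C, 22 in excess
Reagents that add atoms: none
Why: Palladium-catalysed coupling of a sulfonyl chloride with a vinylstannane gives the vinyl sulfone; excess bis-stannane keeps it at mono-coupling.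

Step 17
Reactants: 21 carboxylic acid; 24 (E)-tributyl[2-(phenylsulfonyl)ethenyl]stannane
Product: 25 seco acid: acetonide carboxylic acid with the (4Z)-C6–C5=C4(CH3)–C3(=O)–C2=C1–SO2Ph chain and 13-OTBDPS lactone (C10 and C11 epimers)
Conditions: CO (1 atm), Pd2(dba)3 (5 mol %), AsPh3 (20 mol %), CuI (10 mol %), NMP, 45 °C
Reagents that add atoms: carbon monoxide, [C-]#[O+]
Why: Carbonylative Stille coupling: oxidative addition to the vinyl iodide with retention of the Z geometry, CO insertion and transfer of the sulfonylvinyl group form C3–C4 and the β-sulfonyl enone in one step. The weakly nucleophilic arsine ligand limits addition to the product, and the alkene geometry at C1=C2 is of no consequence for step 18.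

Step 18
Reactants: 25 seco acid
Product: 27 ten-membered dienone with 8,10-acetonide and 13-OTBDPS lactone (6R,7R,8R,10R; 1E,4Z; C11 epimers), via cesium carboxylate 26 (not isolated)
Conditions: 4CzIPN (5 mol %), Cs2CO3 (0.6 equiv), degassed DMSO/MeCN (1:4), 1 mM, blue LEDs (450 nm), rt
Reagents that add atoms: none
Why: Proposed new method: photoexcited 4CzIPN oxidises carboxylate 26 and loss of CO2 gives the tertiary α-oxy radical at C10 of the dioxane, the same radical from both C10 epimers, so the step is stereoconvergent. The nucleophilic radical adds to C1, the sulfonyl-bearing β-carbon of the enone (10-endo-trig closure of the carbocycle), giving an α-keto radical at C2; β-scission of the phenylsulfonyl radical restores C1=C2, and the reduced photocatalyst converts that radical into sulfinate, closing the cycle. The closest known reactions are visible-light decarboxylative alkenylation of α-oxy and α-amino acids with vinyl sulfones and decarboxylative radical macrocyclisation onto acrylamides; closure of a ten-membered carbocycle in this way has not been shown. C10 is controlled by C8 through the dioxane chair: C7 sits equatorial, the radical reacts on its axial lobe (anomeric stabilisation, as in axial trapping of 2-oxanyl and 1,3-dioxan-4-yl radicals), C1 becomes axial and the methyl equatorial, which is the 8,10-anti, 10R arrangement. The E geometry at C1=C2 is expected because the α-keto radical can rotate before the sulfonyl radical leaves, while the Z alkene C4=C5 is already fixed. Attack on C5 (6-exo) or hydrogen transfer from C6–H would need C7 and the radical lobe both axial on the dioxane, a 2,4-dioxabicyclo[3.3.1]nonane with an inward acetonide methyl, so both are disfavoured, and C13 is saturated and cannot trap the radical. The step needs regioselective addition at C1 and not C2; the ketone secures this because only addition at C1 gives a stabilised radical that can expel the sulfonyl group.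

Step 19
Reactants: 27 ten-membered dienone acetonide
Product: 28 8,10-diol (13-OTBDPS)
Conditions: AcOH/H2O/THF (3:1:1), 35 °C
Reagents that add atoms: none
Why: Acid hydrolysis of the acetonide; the anti-1,3-diol acetonide carries an axial substituent and is labile, while the TBDPS ether and the tertiary carbinol, deactivated by the enone, persist.

Step 20
Reactants: 28 8,10-diol; 29 tiglic acid
Product: 30 8-O-tiglate (13-OTBDPS, free 10-OH)
Conditions: 2,4,6-trichlorobenzoyl chloride, Et3N, toluene, rt; then 28, DMAP, rt
Reagents that add atoms: none
Why: Yamaguchi esterification through the mixed anhydride acylates the secondary C8 hydroxyl; the tertiary C10 hydroxyl is inert, and fast acylation limits the time O8 is free beside the lactone.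

Step 21
Reactants: 30 8-O-tiglate
Product: 31 13-hydroxy compound
Conditions: HF·pyridine, pyridine, THF, 0 °C to rt
Reagents that add atoms: none
Why: Fluoride cleavage of the primary TBDPS ether under buffered, non-basic conditions that spare the tiglate, lactone and dienone.

Step 22
Reactants: 31 13-hydroxy compound
Product: 33 eupaheliangolide A, via C13 mesylate 32 (not isolated)
Conditions: MsCl, Et3N, CH2Cl2, 0 °C; then DBU, 0 °C
Reagents that add atoms: none
Why: Mesylation of the primary hydroxyl and E1cB elimination through the lactone enolate restore the exocyclic methylene and remove the C11 stereocentre; the tertiary alcohol is not mesylated under these conditions.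

## Compound list

1 | acrolein | C=CC=O | starting material
2 | 1-propynylmagnesium bromide | CC#C[Mg]Br | starting material
3 | rac-hex-1-en-4-yn-3-ol | C=CC(O)C#CC | intermediate
4 | rac-(4Z)-5-iodohexa-1,4-dien-3-ol | C=CC(O)/C=C(/C)I | intermediate
5 | (3S,4Z)-5-iodohexa-1,4-dien-3-ol | C=C[C@H](O)/C=C(/C)I | intermediate
6 | 2-(bromomethyl)prop-2-enoic acid | C=C(CBr)C(=O)O | starting material
7 | (3S,4Z)-5-iodohexa-1,4-dien-3-yl 2-(bromomethyl)prop-2-enoate | C=C[C@H](OC(=O)C(=C)CBr)/C=C(/C)I | intermediate
8 | (5S)-3-(bromomethyl)-5-[(1Z)-2-iodoprop-1-en-1-yl]furan-2(5H)-one | BrCC1=C[C@@H](/C=C(/C)I)OC1=O | intermediate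
9 | 1-[(tert-butyldimethylsilyl)oxy]propan-2-one | CC(=O)CO[Si](C)(C)C(C)(C)C | starting material
10 | allylmagnesium bromide | C=CC[Mg]Br | starting material
11 | rac-1-[(tert-butyldimethylsilyl)oxy]-2-methylpent-4-en-2-ol | C=CCC(C)(O)CO[Si](C)(C)C(C)(C)C | intermediate
12 | rac-4-[(tert-butyldimethylsilyl)oxy]-3-hydroxy-3-methylbutanal | O=CCC(C)(O)CO[Si](C)(C)C(C)(C)C | intermediate
13 | (4R,5S)-4-[(1S)-4-[(tert-butyldimethylsilyl)oxy]-1,3-dihydroxy-3-methylbutyl]-5-[(1Z)-2-iodoprop-1-en-1-yl]-3-methylideneoxolan-2-one (7R,8S in target numbering; the C6 arrangement is that of the target, its descriptor is S only because iodine outranks C7; C10 epimers) | C=C1C(=O)O[C@H](/C=C(/C)I)[C@H]1[C@@H](O)CC(C)(O)CO[Si](C)(C)C(C)(C)C | intermediate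
14 | C13 pinacol boronate of 13 (CH2Bpin on C11) | CC1(C)OB(CC2C(=O)O[C@H](/C=C(/C)I)[C@H]2[C@@H](O)CC(C)(O)CO[Si](C)(C)C(C)(C)C)OC1(C)C | intermediate (not isolated)
15 | (8S) 13-hydroxy lactone: 3-(hydroxymethyl)oxolan-2-one with the side chains of 13 (C10 and C11 epimers) | OCC1C(=O)O[C@H](/C=C(/C)I)[C@H]1[C@@H](O)CC(C)(O)CO[Si](C)(C)C(C)(C)C | intermediate
16 | (8S) 13-O-TBDPS ether of 15 | CC(C)(C)[Si](OCC1C(=O)O[C@H](/C=C(/C)I)[C@H]1[C@@H](O)CC(C)(O)CO[Si](C)(C)C(C)(C)C)(c1ccccc1)c1ccccc1 | intermediate
17 | (8R) 8-O-(4-nitrobenzoate) | CC(C)(C)[Si](OCC1C(=O)O[C@H](/C=C(/C)I)[C@H]1[C@H](OC(=O)c1ccc(cc1)[N+](=O)[O-])CC(C)(O)CO[Si](C)(C)C(C)(C)C)(c1ccccc1)c1ccccc1 | intermediate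
18 | (8R) 8,10-diol | CC(C)(C)[Si](OCC1C(=O)O[C@H](/C=C(/C)I)[C@H]1[C@H](O)CC(C)(O)CO[Si](C)(C)C(C)(C)C)(c1ccccc1)c1ccccc1 | intermediate
19 | 8,10-acetonide: 2,2,6-trimethyl-1,3-dioxane with CH2OTBS on C10 and the lactone on C8 (8R) | CC(C)(C)[Si](OCC1C(=O)O[C@H](/C=C(/C)I)[C@H]1[C@H]2CC(C)(CO[Si](C)(C)C(C)(C)C)OC(C)(C)O2)(c1ccccc1)c1ccccc1 | intermediate
20 | acetonide primary alcohol (CH2OH on C10) | CC(C)(C)[Si](OCC1C(=O)O[C@H](/C=C(/C)I)[C@H]1[C@H]2CC(C)(CO)OC(C)(C)O2)(c1ccccc1)c1ccccc1 | intermediate
21 | acetonide carboxylic acid (CO2H on C10) with vinyl iodide | CC(C)(C)[Si](OCC1C(=O)O[C@H](/C=C(/C)I)[C@H]1[C@H]2CC(C)(C(=O)O)OC(C)(C)O2)(c1ccccc1)c1ccccc1 | intermediate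
22 | (E)-1,2-bis(tributylstannyl)ethene | CCCC[Sn](CCCC)(CCCC)/C=C/[Sn](CCCC)(CCCC)CCCC | starting material
23 | benzenesulfonyl chloride | O=S(=O)(Cl)c1ccccc1 | starting material
24 | (E)-tributyl[2-(phenylsulfonyl)ethenyl]stannane | CCCC[Sn](CCCC)(CCCC)/C=C/S(=O)(=O)c1ccccc1 | intermediate
25 | seco acid: acetonide carboxylic acid with (1E,4Z) β-sulfonyl dienone chain and 13-OTBDPS lactone (6R,7R,8R; C10 and C11 epimers) | CC(C)(C)[Si](OCC1C(=O)O[C@H](/C=C(/C)C(=O)/C=C/S(=O)(=O)c3ccccc3)[C@H]1[C@H]2CC(C)(C(=O)O)OC(C)(C)O2)(c1ccccc1)c1ccccc1 | intermediate
26 | cesium carboxylate of 25 | CC(C)(C)[Si](OCC1C(=O)O[C@H](/C=C(/C)C(=O)/C=C/S(=O)(=O)c3ccccc3)[C@H]1[C@H]2CC(C)(C(=O)[O-])OC(C)(C)O2)(c1ccccc1)c1ccccc1.[Cs+] | intermediate (not isolated)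
27 | ten-membered (1E,4Z)-dienone with 8,10-acetonide and 13-OTBDPS lactone (6R,7R,8R,10R; C11 epimers) | CC(C)(C)[Si](OCC1C(=O)O[C@@H]2/C=C(/C)C(=O)/C=C/[C@]3(C)OC(C)(C)O[C@H](C3)[C@@H]12)(c1ccccc1)c1ccccc1 | intermediate
28 | 8,10-diol, 13-OTBDPS | CC(C)(C)[Si](OCC1C(=O)O[C@@H]2/C=C(/C)C(=O)/C=C/[C@](C)(O)C[C@@H](O)[C@@H]12)(c1ccccc1)c1ccccc1 | intermediate
29 | tiglic acid | C/C=C(\C)C(=O)O | starting material
30 | 8-O-tiglate, 13-OTBDPS | CC(C)(C)[Si](OCC1C(=O)O[C@@H]2/C=C(/C)C(=O)/C=C/[C@](C)(O)C[C@@H](OC(=O)/C(C)=C/C)[C@@H]12)(c1ccccc1)c1ccccc1 | intermediate
31 | 13-hydroxy-11,13-dihydro compound (8-O-tiglate) | OCC1C(=O)O[C@@H]2/C=C(/C)C(=O)/C=C/[C@](C)(O)C[C@@H](OC(=O)/C(C)=C/C)[C@@H]12 | intermediate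
32 | C13 mesylate of 31 | CS(=O)(=O)OCC1C(=O)O[C@@H]2/C=C(/C)C(=O)/C=C/[C@](C)(O)C[C@@H](OC(=O)/C(C)=C/C)[C@@H]12 | intermediate (not isolated)
33 | eupaheliangolide A | C=C1C(=O)O[C@@H]2/C=C(/C)C(=O)/C=C/[C@](C)(O)C[C@@H](OC(=O)/C(C)=C/C)[C@@H]12 | target

## Step count and risks

Total: 22 steps. Longest linear sequence: 19 steps (1–5, 8–15, 17–22, from acrolein 1).

**Step 18 (key step).** The most likely failures are:
- hydrogen abstraction by the C10 radical from solvent before it cyclises (net protodecarboxylation);
- closure onto C5 or hydrogen transfer from C6–H through a boat-like dioxane;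
- attack on the equatorial lobe, which is less shielded by the axial acetonide methyl, giving the C10 epimer;
- formation of the Z isomer at C1=C2;
- dark addition–elimination of the carboxylate on the sulfonyl enone.

The ten-membered closure is slow relative to these processes and the stereochemical model has not been tested on a macrocycle. Fallback with known chemistry: it sets out from the epimer of 20 whose hydroxymethyl group is trans to C7 on the dioxane, so that this carbon becomes C1. Dess–Martin oxidation gives the C1 aldehyde F1. A Wittig reaction with (triphenylphosphoranylidene)acetaldehyde gives the (E)-enal F2. An intramolecular Nozaki–Hiyama–Kishi reaction (CrCl2, catalytic NiCl2, DMSO/THF, high dilution) between the C4 iodide and the C3 aldehyde closes the ring to the cyclic bis-allylic alcohol F3. Oxidation with Dess–Martin periodinane returns to 27. Only half of the epimer mixture is usable unless 12 is made enantiopure.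

**Step 11.** Inversion at the hindered C8 carbinol may be overtaken by elimination towards C7 or C9, by retention through an acyloxyphosphonium pathway, or by phosphorane formation with the neighbouring tertiary hydroxyl. Fallback: from 16, Dess–Martin oxidation gives the C8 ketone F4; reduction with catecholborane under (S)-2-methyl-CBS-oxazaborolidine control (the branched C7 side as the large group) should deliver the 8R alcohol and rejoins the route at 18.

**Step 8.** Facial or simple diastereoselectivity may be low, the zinc alkoxide may induce lactone migration to O8, or the bromide may be reduced. Should the adduct prove to be 8R already, steps 11 and 12 are omitted. Fallback: the allylmetal is replaced by an allylboronate made before the ring is closed. From 7, copper-catalysed borylation (B2pin2, CuCl, LiCl, KOAc, DMF, rt), in which substitution with and without allylic shift leads to the same product, gives the 2-(borylmethyl)acrylate F5. Ring-closing metathesis with the second-generation Grubbs catalyst gives the butenolide allylic pinacol boronate F6. Its Sc(OTf)3-catalysed allylboration of 12, a tighter chair without a metal alkoxide, rejoins the route at 13.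

**Step 17.** Transmetallation of the electron-poor stannane may be slow, leading to hydrolysis of the acylpalladium or coupling without CO, and ligand may add to the sulfonyl enone. Fallback: from 21, carbonylative Stille coupling with tributyl(ethynyl)stannane, a fast-transferring group, gives the ynone F7; conjugate addition of benzenesulfinic acid (PhSO2Na, AcOH) gives 25, in which either alkene geometry serves.

**Step 22.** Once the methylene lactone is formed C7–H is vinylogously acidic, so DBU may expel tiglate across C7–C8 or epimerise C7. Fallback: from 27 the order is changed. HF·pyridine gives the 13-hydroxy acetonide F8, mesylation and elimination give the methylene lactone acetonide F9, and aqueous acetic acid gives the 8,10-diol F10, which is 8-O-destigloyl eupaheliangolide A. Yamaguchi tigloylation with 29 then ends at 33, so the ester never meets DBU.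

## Further compounds

F1 | step 18 | C1 aldehyde of the 10R-configured acetonide (CHO on C10, vinyl iodide at C4) | CC(C)(C)[Si](OCC1C(=O)O[C@H](/C=C(/C)I)[C@H]1[C@H]2C[C@](C)(C=O)OC(C)(C)O2)(c1ccccc1)c1ccccc1
F2 | step 18 | (E)-enal (C10–C1=C2–C3HO) with vinyl iodide at C4 | CC(C)(C)[Si](OCC1C(=O)O[C@H](/C=C(/C)I)[C@H]1[C@H]2C[C@](C)(/C=C/C=O)OC(C)(C)O2)(c1ccccc1)c1ccccc1
F3 | step 18 | ten-membered C3 bis-allylic alcohol with 8,10-acetonide (C3 epimers) | CC(C)(C)[Si](OCC1C(=O)O[C@@H]2/C=C(/C)C(O)/C=C/[C@]3(C)OC(C)(C)O[C@H](C3)[C@@H]12)(c1ccccc1)c1ccccc1
F4 | step 11 | C8 ketone of 16 | CC(C)(C)[Si](OCC1C(=O)O[C@H](/C=C(/C)I)[C@H]1C(=O)CC(C)(O)CO[Si](C)(C)C(C)(C)C)(c1ccccc1)c1ccccc1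
F5 | step 8 | (3S,4Z)-5-iodohexa-1,4-dien-3-yl 2-[(4,4,5,5-tetramethyl-1,3,2-dioxaborolan-2-yl)methyl]prop-2-enoate | C=C[C@H](OC(=O)C(=C)CB1OC(C)(C)C(C)(C)O1)/C=C(/C)I
F6 | step 8 | (5S)-5-[(1Z)-2-iodoprop-1-en-1-yl]-3-[(4,4,5,5-tetramethyl-1,3,2-dioxaborolan-2-yl)methyl]furan-2(5H)-one | CC1(C)OB(CC2=C[C@@H](/C=C(/C)I)OC2=O)OC1(C)C
F7 | step 17 | terminal ynone (C3(=O)–C≡CH) of the acetonide acid | CC(C)(C)[Si](OCC1C(=O)O[C@H](/C=C(/C)C(=O)C#C)[C@H]1[C@H]2CC(C)(C(=O)O)OC(C)(C)O2)(c1ccccc1)c1ccccc1
F8 | step 22 | 13-hydroxy ten-membered dienone acetonide | OCC1C(=O)O[C@@H]2/C=C(/C)C(=O)/C=C/[C@]3(C)OC(C)(C)O[C@H](C3)[C@@H]12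
F9 | step 22 | methylene lactone dienone acetonide | C=C1C(=O)O[C@@H]2/C=C(/C)C(=O)/C=C/[C@]3(C)OC(C)(C)O[C@H](C3)[C@@H]12
F10 | step 22 | 8-O-destigloyl eupaheliangolide A | C=C1C(=O)O[C@@H]2/C=C(/C)C(=O)/C=C/[C@](C)(O)C[C@@H](O)[C@@H]12
A1 | alternative 1 | ten-membered anti hydroxy ester (6-OH, methyl acrylate on C7, 3-OTBS, 8-OTES, 10-OH) | O[C@@H]1/C=C(/C)[C@H](O[Si](C)(C)C(C)(C)C)/C=C/[C@](C)(O)C[C@@H](O[Si](CC)(CC)CC)[C@H]1C(=C)C(=O)OC
A2 | alternative 2 | ten-membered 3,8-diketone with Z-enone, trans-lactone and C10 carbinol | C=C1C(=O)O[C@@H]2/C=C(/C)C(=O)CC[C@](C)(O)CC(=O)[C@@H]12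
A3 | alternative 3 | 8-O-destigloyl eupaheliangolide A | C=C1C(=O)O[C@@H]2/C=C(/C)C(=O)/C=C/[C@](C)(O)C[C@@H](O)[C@@H]12
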